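**Retrosynthetic overview**
- Last bonds: global O-debenzylation; the (E)-stilbene comes from a Horner–Wadsworth–Emmons olefination of a ring-A aldehyde carried as a methyl ester.
- Each C3–aryl bond is cut back to a 2-aryl-2,3-dihydrobenzofuran-3-carboxylic acid (Ni-catalysed decarboxylative arylation; the C2 aryl group directs trans).
- Each dihydrofuran comes from an intermolecular Evans syn-aldol (the C2–C3 bond) between a [2,6-bis(methoxymethoxy)aryl]acetyl oxazolidinone and 4-(benzyloxy)benzaldehyde, then reductive auxiliary removal and acid-triggered MOM loss with cyclisation.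
- Ring order: the dihydrofuran on ring A first; ring B is then attached at C3 as a boronic acid carrying a masked acetic acid chain; the second dihydrofuran is built on ring B by the same aldol sequence. All benzene rings are bought.
- Building blocks: methyl 4-bromo-3,5-dihydroxybenzoate, resorcinol, 4-(benzyloxy)benzaldehyde, (4S)-4-benzyl-1,3-oxazolidin-2-one, 3,5-bis(benzyloxy)phenylboronic acid, 4-(benzyloxy)benzyl chloride.

Assumption: the SMILES is read as drawn, so both dihydrobenzofurans are 2,3-trans and all four stereocentres are S. Ring A is the benzo ring of the styryl-bearing dihydrobenzofuran and ring B that of the second one.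
Abbreviation in names: DBF-A = (2S,3S)-4-(benzyloxy)-2-[4-(benzyloxy)phenyl]-6-(methoxycarbonyl)-2,3-dihydro-1-benzofuran-3-yl, bonded through C3.

**Route**

Step 1
Reactants: 1 methyl 4-bromo-3,5-dihydroxybenzoate
Product: 2 methyl 4-bromo-3,5-bis(methoxymethoxy)benzoate
Conditions: MOMCl (3 equiv), i-Pr2NEt (4 equiv), CH2Cl2, 0 °C → rt
Reagents that add atoms: chloromethyl methyl ether, COCCl
Why: Williamson-type O-alkylation protects both phenols as MOM ethers, which later serve as the acid-labile trigger for cyclisation.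

Step 2
Reactants: 2 methyl 4-bromo-3,5-bis(methoxymethoxy)benzoate
Product: 3 methyl 3,5-bis(methoxymethoxy)-4-(prop-2-en-1-yl)benzoate
Conditions: allylSnBu3 (1.5 equiv), Pd(PPh3)4 (5 mol %), toluene, 110 °C
Reagents that add atoms: allyltributylstannane, C=CC[Sn](CCCC)(CCCC)CCCC
Why: Stille cross-coupling of the electron-poor aryl bromide puts an allyl group on the carbon between the two MOM ethers.

Step 3
Reactants: 3 methyl 3,5-bis(methoxymethoxy)-4-(prop-2-en-1-yl)benzoate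
Product: 5 methyl 3,5-bis(methoxymethoxy)-4-(2-oxoethyl)benzoate, via vicinal diol 4 (not isolated)
Conditions: OsO4 (2 mol %), NaIO4 (4 equiv), 2,6-lutidine, dioxane/H2O 3:1, rt
Reagents that add atoms: OsO4, O=[Os](=O)(=O)=O (oxygen carrier); NaIO4, [Na+].[O-]I(=O)(=O)=O (terminal oxygen source)
Why: Lemieux–Johnson oxidation dihydroxylates the terminal alkene and cleaves the diol to the arylacetaldehyde with loss of formaldehyde.

Step 4
Reactants: 5 methyl 3,5-bis(methoxymethoxy)-4-(2-oxoethyl)benzoate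
Product: 6 2-[4-(methoxycarbonyl)-2,6-bis(methoxymethoxy)phenyl]acetic acid
Conditions: NaClO2, NaH2PO4, 2-methyl-2-butene, t-BuOH/H2O, 0 °C → rt
Reagents that add atoms: NaClO2, [Na+].[O-]Cl=O
Why: Pinnick oxidation gives the acid under buffered conditions that spare MOM ethers and the methyl ester, with the alkene scavenging HOCl.

Step 5
Reactants: 6 2-[4-(methoxycarbonyl)-2,6-bis(methoxymethoxy)phenyl]acetic acid; 7 (4S)-4-benzyl-1,3-oxazolidin-2-one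
Product: 9 methyl 4-{2-[(4S)-4-benzyl-2-oxo-1,3-oxazolidin-3-yl]-2-oxoethyl}-3,5-bis(methoxymethoxy)benzoate, via mixed pivalic anhydride 8 (not isolated)
Conditions: t-BuCOCl, Et3N, THF, −20 °C; then 7, LiCl, −20 °C → rt
Reagents that add atoms: pivaloyl chloride, CC(C)(C)C(=O)Cl (its acyl group is carried by 8 only)
Why: N-acylation of the oxazolidinone through the mixed anhydride (LiCl/Et3N variant) installs the chiral auxiliary without strong base.

Step 6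
Reactants: 9 methyl 4-{2-[(4S)-4-benzyl-2-oxo-1,3-oxazolidin-3-yl]-2-oxoethyl}-3,5-bis(methoxymethoxy)benzoate; 10 4-(benzyloxy)benzaldehyde
Product: 12 methyl 4-{(1S,2S)-1-[4-(benzyloxy)phenyl]-3-[(4S)-4-benzyl-2-oxo-1,3-oxazolidin-3-yl]-1-hydroxy-3-oxopropan-2-yl}-3,5-bis(methoxymethoxy)benzoate, via (Z)-boron enolate 11 (not isolated)
Conditions: Bu2BOTf (1.2 equiv), i-Pr2NEt (1.4 equiv), CH2Cl2, −78 → 0 °C; then 10, −78 → 0 °C; then pH 7 buffer, MeOH, 30% H2O2, 0 °C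
Reagents that add atoms: dibutylboron triflate, CCCCB(CCCC)OS(=O)(=O)C(F)(F)F (boron is carried by 11 only)
Why: Evans syn-aldol addition, in which the (Z)-boron enolate reacts through a Zimmerman–Traxler chair on the face away from the benzyl group, sets the α-centre S (the later control element for C2) and the carbinol S.

Step 7
Reactants: 12 methyl 4-{(1S,2S)-1-[4-(benzyloxy)phenyl]-3-[(4S)-4-benzyl-2-oxo-1,3-oxazolidin-3-yl]-1-hydroxy-3-oxopropan-2-yl}-3,5-bis(methoxymethoxy)benzoate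
Product: 13 methyl 4-{(1S,2R)-1-[4-(benzyloxy)phenyl]-1,3-dihydroxypropan-2-yl}-3,5-bis(methoxymethoxy)benzoate
Conditions: LiBH4 (1.5 equiv), MeOH (1.5 equiv), THF, 0 °C
Reagents that add atoms: none
Why: Reductive cleavage of the activated imide gives the primary alcohol and returns the auxiliary, while the less electrophilic aryl methyl ester and both stereocentres are untouched (the descriptor changes by priority only).

Step 8
Reactants: 13 methyl 4-{(1S,2R)-1-[4-(benzyloxy)phenyl]-1,3-dihydroxypropan-2-yl}-3,5-bis(methoxymethoxy)benzoate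
Product: 15 methyl (2S,3R)-2-[4-(benzyloxy)phenyl]-4-hydroxy-3-(hydroxymethyl)-2,3-dihydro-1-benzofuran-6-carboxylate, via bis-phenol triol 14 (not isolated)
Conditions: HCl (1.25 M in MeOH), 0 °C → rt
Reagents that add atoms: none
Why: Acidic methanolysis removes both MOM ethers and ionises the 4-alkoxybenzylic alcohol, and 5-exo capture of the cation by either of the two equivalent phenols (SN1 cycloetherification) places the C2 aryl group trans to the aldol-derived C3 substituent, so C2 becomes S.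

Step 9
Reactants: 15 methyl (2S,3R)-2-[4-(benzyloxy)phenyl]-4-hydroxy-3-(hydroxymethyl)-2,3-dihydro-1-benzofuran-6-carboxylate
Product: 16 methyl (2S,3R)-4-(benzyloxy)-2-[4-(benzyloxy)phenyl]-3-(hydroxymethyl)-2,3-dihydro-1-benzofuran-6-carboxylate
Conditions: BnBr (1.1 equiv), K2CO3, acetone, 50 °C
Reagents that add atoms: benzyl bromide, BrCc1ccccc1
Why: Williamson etherification is selective for the phenol because K2CO3 does not deprotonate the primary alcohol.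

Step 10
Reactants: 16 methyl (2S,3R)-4-(benzyloxy)-2-[4-(benzyloxy)phenyl]-3-(hydroxymethyl)-2,3-dihydro-1-benzofuran-6-carboxylate
Product: 18 (2S,3S)-4-(benzyloxy)-2-[4-(benzyloxy)phenyl]-6-(methoxycarbonyl)-2,3-dihydro-1-benzofuran-3-carboxylic acid, via aldehyde 17 (not isolated)
Conditions: TEMPO (0.2 equiv), PhI(OAc)2 (2.5 equiv), MeCN/H2O 1:1, rt
Reagents that add atoms: water, O
Why: Oxoammonium (TEMPO) oxidation of the primary alcohol through the aldehyde hydrate gives the acid, and C2 is untouched while the C3 configuration no longer matters because step 17 erases it.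

Step 11
Reactants: 18 (2S,3S)-4-(benzyloxy)-2-[4-(benzyloxy)phenyl]-6-(methoxycarbonyl)-2,3-dihydro-1-benzofuran-3-carboxylic acid
Product: 19 6-methyl 3-(4,5,6,7-tetrachloro-1,3-dioxoisoindolin-2-yl) (2S,3S)-4-(benzyloxy)-2-[4-(benzyloxy)phenyl]-2,3-dihydro-1-benzofuran-3,6-dicarboxylate
Conditions: N-hydroxytetrachlorophthalimide, i-PrN=C=N-i-Pr, DMAP (cat.), CH2Cl2, rt
Reagents that add atoms: N-hydroxytetrachlorophthalimide, ON1C(=O)c2c(Cl)c(Cl)c(Cl)c(Cl)c2C1=O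
Why: Carbodiimide (Steglich-type) esterification gives the redox-active ester needed for the decarboxylative coupling.

Step 12
Reactants: 20 resorcinol
Product: 21 1,3-bis(methoxymethoxy)benzene
Conditions: MOMCl (2.5 equiv), i-Pr2NEt (3 equiv), CH2Cl2, 0 °C → rt
Reagents that add atoms: chloromethyl methyl ether, COCCl
Why: Williamson-type O-alkylation gives the bis-MOM ether, which both protects the phenols and directs the next lithiation.

Step 13
Reactants: 21 1,3-bis(methoxymethoxy)benzene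
Product: 23 2-[2,6-bis(methoxymethoxy)phenyl]ethan-1-ol, via aryllithium 22 (not isolated)
Conditions: n-BuLi (1.1 equiv), THF, 0 °C; then ethylene oxide (2 equiv, THF solution), 0 °C → rt
Reagents that add atoms: n-butyllithium, [Li]CCCC (lithium is carried by 22 only); ethylene oxide, C1CO1
Why: Directed ortho-lithiation occurs at the carbon flanked by both MOM ethers and the aryllithium opens the epoxide to give the two-carbon alcohol.

Step 14
Reactants: 23 2-[2,6-bis(methoxymethoxy)phenyl]ethan-1-ol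
Product: 24 tert-butyl{2-[2,6-bis(methoxymethoxy)phenyl]ethoxy}dimethylsilane
Conditions: TBSCl, imidazole, DMF, rt
Reagents that add atoms: tert-butyldimethylsilyl chloride, CC(C)(C)[Si](C)(C)Cl
Why: Silylation masks the primary alcohol (the future acetic acid carbon) through the borylation and coupling.

Step 15
Reactants: 24 tert-butyl{2-[2,6-bis(methoxymethoxy)phenyl]ethoxy}dimethylsilane
Product: 25 tert-butyl{2-[2,6-bis(methoxymethoxy)-4-(4,4,5,5-tetramethyl-1,3,2-dioxaborolan-2-yl)phenyl]ethoxy}dimethylsilane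
Conditions: [Ir(OMe)(cod)]2 (1.5 mol %), 4,4'-di-tert-butyl-2,2'-bipyridine (3 mol %), B2pin2 (1.0 equiv), THF, 80 °C
Reagents that add atoms: bis(pinacolato)diboron, CC1(C)OB(OC1(C)C)B1OC(C)(C)C(C)(C)O1
Why: Sterically controlled Ir-catalysed C–H borylation takes place at the only C–H without an ortho substituent, meta to both oxygens, which electrophilic chemistry cannot reach.

Step 16
Reactants: 25 tert-butyl{2-[2,6-bis(methoxymethoxy)-4-(4,4,5,5-tetramethyl-1,3,2-dioxaborolan-2-yl)phenyl]ethoxy}dimethylsilane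
Product: 26 [4-(2-{[tert-butyl(dimethyl)silyl]oxy}ethyl)-3,5-bis(methoxymethoxy)phenyl]boronic acid
Conditions: NaIO4 (3 equiv), NH4OAc (3 equiv), acetone/H2O 1:1, rt
Reagents that add atoms: water, O
Why: Oxidative cleavage of the pinacol by periodate under buffered conditions frees the boronic acid without harming the MOM and silyl ethers.

Step 17
Reactants: 19 6-methyl 3-(4,5,6,7-tetrachloro-1,3-dioxoisoindolin-2-yl) (2S,3S)-4-(benzyloxy)-2-[4-(benzyloxy)phenyl]-2,3-dihydro-1-benzofuran-3,6-dicarboxylate; 26 [4-(2-{[tert-butyl(dimethyl)silyl]oxy}ethyl)-3,5-bis(methoxymethoxy)phenyl]boronic acid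
Product: 27 tert-butyl{2-[4-(DBF-A)-2,6-bis(methoxymethoxy)phenyl]ethoxy}dimethylsilane
Conditions: NiCl2·6H2O (20 mol %), 4,7-diphenyl-1,10-phenanthroline (22 mol %), Et3N (10 equiv), 26 (3 equiv), 1,4-dioxane/DMF 10:1, 75 °C
Reagents that add atoms: none
Why: Ni-catalysed decarboxylative Suzuki-type coupling of the redox-active ester generates the planar C3 benzylic radical, and the aryl group is delivered to the face opposite the C2 aryl group, so the new C3 centre is S (2,3-trans).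

Step 18
Reactants: 27 tert-butyl{2-[4-(DBF-A)-2,6-bis(methoxymethoxy)phenyl]ethoxy}dimethylsilane
Product: 28 2-[4-(DBF-A)-2,6-bis(methoxymethoxy)phenyl]ethan-1-ol
Conditions: Bu4NF, THF, 0 °C → rt
Reagents that add atoms: none
Why: Fluoride desilylation frees the primary alcohol without affecting esters, MOM or benzyl ethers.

Step 19
Reactants: 28 2-[4-(DBF-A)-2,6-bis(methoxymethoxy)phenyl]ethan-1-ol
Product: 30 2-[4-(DBF-A)-2,6-bis(methoxymethoxy)phenyl]acetic acid, via arylacetaldehyde 29 (not isolated)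
Conditions: TEMPO (0.2 equiv), PhI(OAc)2 (2.5 equiv), MeCN/H2O 1:1, rt
Reagents that add atoms: water, O
Why: Oxoammonium (TEMPO) oxidation takes the primary alcohol through the aldehyde hydrate to the arylacetic acid under near-neutral conditions.

Step 20
Reactants: 30 2-[4-(DBF-A)-2,6-bis(methoxymethoxy)phenyl]acetic acid; 7 (4S)-4-benzyl-1,3-oxazolidin-2-one
Product: 32 (4S)-4-benzyl-3-{2-[4-(DBF-A)-2,6-bis(methoxymethoxy)phenyl]acetyl}-1,3-oxazolidin-2-one, via mixed pivalic anhydride 31 (not isolated)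
Conditions: t-BuCOCl, Et3N, THF, −20 °C; then 7, LiCl, −20 °C → rt
Reagents that add atoms: pivaloyl chloride, CC(C)(C)C(=O)Cl (its acyl group is carried by 31 only)
Why: N-acylation through the mixed anhydride installs the auxiliary for the second aldol, and the aryl methyl ester is inert to these conditions.

Step 21
Reactants: 32 (4S)-4-benzyl-3-{2-[4-(DBF-A)-2,6-bis(methoxymethoxy)phenyl]acetyl}-1,3-oxazolidin-2-one; 10 4-(benzyloxy)benzaldehyde
Product: 34 (4S)-4-benzyl-3-{(2S,3S)-3-[4-(benzyloxy)phenyl]-2-[4-(DBF-A)-2,6-bis(methoxymethoxy)phenyl]-3-hydroxypropanoyl}-1,3-oxazolidin-2-one, via (Z)-boron enolate 33 (not isolated)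
Conditions: Bu2BOTf (1.3 equiv), i-Pr2NEt (1.5 equiv), CH2Cl2, −78 → 0 °C; then 10, −78 → 0 °C; then pH 7 buffer, MeOH, 30% H2O2, 0 °C
Reagents that add atoms: dibutylboron triflate, CCCCB(CCCC)OS(=O)(=O)C(F)(F)F (boron is carried by 33 only)
Why: Second Evans syn-aldol addition, controlled by the auxiliary through the Zimmerman–Traxler chair and not by the remote dihydrobenzofuran, sets the α-centre S and the carbinol S.

Step 22
Reactants: 34 (4S)-4-benzyl-3-{(2S,3S)-3-[4-(benzyloxy)phenyl]-2-[4-(DBF-A)-2,6-bis(methoxymethoxy)phenyl]-3-hydroxypropanoyl}-1,3-oxazolidin-2-one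
Product: 35 (1S,2R)-1-[4-(benzyloxy)phenyl]-2-[4-(DBF-A)-2,6-bis(methoxymethoxy)phenyl]propane-1,3-diol
Conditions: LiBH4 (1.5 equiv), MeOH (1.5 equiv), THF, 0 °C
Reagents that add atoms: none
Why: Reductive cleavage of the imide gives the diol and the recovered auxiliary, and the ring-A methyl ester survives at 0 °C.

Step 23
Reactants: 35 (1S,2R)-1-[4-(benzyloxy)phenyl]-2-[4-(DBF-A)-2,6-bis(methoxymethoxy)phenyl]propane-1,3-diol
Product: 37 (2S,3R)-2-[4-(benzyloxy)phenyl]-6-(DBF-A)-3-(hydroxymethyl)-2,3-dihydro-1-benzofuran-4-ol, via bis-phenol triol 36 (not isolated)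
Conditions: HCl (1.25 M in MeOH), 0 °C → rt
Reagents that add atoms: none
Why: MOM removal and SN1 cycloetherification through the 4-alkoxybenzylic cation close the second dihydrofuran with the C2 aryl group trans to the C3 substituent (C2 becomes S), and the first dihydrofuran is already the thermodynamic trans isomer.

Step 24
Reactants: 37 (2S,3R)-2-[4-(benzyloxy)phenyl]-6-(DBF-A)-3-(hydroxymethyl)-2,3-dihydro-1-benzofuran-4-ol
Product: 38 [(2S,3R)-4-(benzyloxy)-2-[4-(benzyloxy)phenyl]-6-(DBF-A)-2,3-dihydro-1-benzofuran-3-yl]methanol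
Conditions: BnBr (1.1 equiv), K2CO3, acetone, 50 °C
Reagents that add atoms: benzyl bromide, BrCc1ccccc1
Why: Williamson etherification caps the single phenol selectively over the primary alcohol.

Step 25
Reactants: 38 [(2S,3R)-4-(benzyloxy)-2-[4-(benzyloxy)phenyl]-6-(DBF-A)-2,3-dihydro-1-benzofuran-3-yl]methanol
Product: 40 (2S,3S)-4-(benzyloxy)-2-[4-(benzyloxy)phenyl]-6-(DBF-A)-2,3-dihydro-1-benzofuran-3-carboxylic acid, via aldehyde 39 (not isolated)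
Conditions: TEMPO (0.2 equiv), PhI(OAc)2 (2.5 equiv), MeCN/H2O 1:1, rt
Reagents that add atoms: water, O
Why: Oxoammonium (TEMPO) oxidation gives the acid, and only the C2 centres must stay fixed, which they do because they are not enolisable.

Step 26
Reactants: 40 (2S,3S)-4-(benzyloxy)-2-[4-(benzyloxy)phenyl]-6-(DBF-A)-2,3-dihydro-1-benzofuran-3-carboxylic acid
Product: 41 4,5,6,7-tetrachloro-1,3-dioxoisoindolin-2-yl (2S,3S)-4-(benzyloxy)-2-[4-(benzyloxy)phenyl]-6-(DBF-A)-2,3-dihydro-1-benzofuran-3-carboxylate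
Conditions: N-hydroxytetrachlorophthalimide, i-PrN=C=N-i-Pr, DMAP (cat.), CH2Cl2, rt
Reagents that add atoms: N-hydroxytetrachlorophthalimide, ON1C(=O)c2c(Cl)c(Cl)c(Cl)c(Cl)c2C1=O
Why: Carbodiimide (Steglich-type) esterification gives the second redox-active ester.

Step 27
Reactants: 41 4,5,6,7-tetrachloro-1,3-dioxoisoindolin-2-yl (2S,3S)-4-(benzyloxy)-2-[4-(benzyloxy)phenyl]-6-(DBF-A)-2,3-dihydro-1-benzofuran-3-carboxylate; 42 3,5-bis(benzyloxy)phenylboronic acid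
Product: 43 methyl (2S,3S)-4-(benzyloxy)-3-{(2S,3S)-4-(benzyloxy)-3-[3,5-bis(benzyloxy)phenyl]-2-[4-(benzyloxy)phenyl]-2,3-dihydro-1-benzofuran-6-yl}-2-[4-(benzyloxy)phenyl]-2,3-dihydro-1-benzofuran-6-carboxylate
Conditions: NiCl2·6H2O (20 mol %), 4,7-diphenyl-1,10-phenanthroline (22 mol %), Et3N (10 equiv), 42 (3 equiv), 1,4-dioxane/DMF 10:1, 75 °C
Reagents that add atoms: none
Why: Second Ni-catalysed decarboxylative Suzuki-type coupling, in which the C3 radical is arylated anti to the neighbouring C2 aryl group, sets the last stereocentre S (trans).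

Step 28
Reactants: 43 methyl (2S,3S)-4-(benzyloxy)-3-{(2S,3S)-4-(benzyloxy)-3-[3,5-bis(benzyloxy)phenyl]-2-[4-(benzyloxy)phenyl]-2,3-dihydro-1-benzofuran-6-yl}-2-[4-(benzyloxy)phenyl]-2,3-dihydro-1-benzofuran-6-carboxylate
Product: 44 [(2S,3S)-4-(benzyloxy)-3-{(2S,3S)-4-(benzyloxy)-3-[3,5-bis(benzyloxy)phenyl]-2-[4-(benzyloxy)phenyl]-2,3-dihydro-1-benzofuran-6-yl}-2-[4-(benzyloxy)phenyl]-2,3-dihydro-1-benzofuran-6-yl]methanol
Conditions: i-Bu2AlH (3 equiv), CH2Cl2, −78 → 0 °C; Rochelle salt work-up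
Reagents that add atoms: none
Why: Hydride reduction of the only ester in the molecule gives the benzylic alcohol, with ethers and stereocentres inert.

Step 29
Reactants: 44 [(2S,3S)-4-(benzyloxy)-3-{(2S,3S)-4-(benzyloxy)-3-[3,5-bis(benzyloxy)phenyl]-2-[4-(benzyloxy)phenyl]-2,3-dihydro-1-benzofuran-6-yl}-2-[4-(benzyloxy)phenyl]-2,3-dihydro-1-benzofuran-6-yl]methanol
Product: 45 (2S,3S)-4-(benzyloxy)-3-{(2S,3S)-4-(benzyloxy)-3-[3,5-bis(benzyloxy)phenyl]-2-[4-(benzyloxy)phenyl]-2,3-dihydro-1-benzofuran-6-yl}-2-[4-(benzyloxy)phenyl]-2,3-dihydro-1-benzofuran-6-carbaldehyde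
Conditions: MnO2 (activated, excess), CH2Cl2, rt
Reagents that add atoms: none
Why: Selective heterogeneous oxidation of the benzylic alcohol stops at the aldehyde.

Step 30
Reactants: 46 4-(benzyloxy)benzyl chloride
Product: 47 diethyl [4-(benzyloxy)benzyl]phosphonate
Conditions: P(OEt)3 (neat), 140 °C
Reagents that add atoms: triethyl phosphite, CCOP(OCC)OCC
Why: Michaelis–Arbuzov reaction of the benzylic chloride gives the phosphonate for the olefination.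

Step 31
Reactants: 45 (2S,3S)-4-(benzyloxy)-3-{(2S,3S)-4-(benzyloxy)-3-[3,5-bis(benzyloxy)phenyl]-2-[4-(benzyloxy)phenyl]-2,3-dihydro-1-benzofuran-6-yl}-2-[4-(benzyloxy)phenyl]-2,3-dihydro-1-benzofuran-6-carbaldehyde; 47 diethyl [4-(benzyloxy)benzyl]phosphonate
Product: 48 (2S,3S)-4-(benzyloxy)-3-{(2S,3S)-4-(benzyloxy)-3-[3,5-bis(benzyloxy)phenyl]-2-[4-(benzyloxy)phenyl]-2,3-dihydro-1-benzofuran-6-yl}-2-[4-(benzyloxy)phenyl]-6-{(E)-2-[4-(benzyloxy)phenyl]ethenyl}-2,3-dihydro-1-benzofuran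
Conditions: 47 (1.5 equiv), KOtBu (1.5 equiv), THF, 0 °C; then 45, 0 °C → rt
Reagents that add atoms: none
Why: Horner–Wadsworth–Emmons olefination with a benzylic phosphonate gives the (E)-stilbene under thermodynamic control.

Step 32
Reactants: 48 (2S,3S)-4-(benzyloxy)-3-{(2S,3S)-4-(benzyloxy)-3-[3,5-bis(benzyloxy)phenyl]-2-[4-(benzyloxy)phenyl]-2,3-dihydro-1-benzofuran-6-yl}-2-[4-(benzyloxy)phenyl]-6-{(E)-2-[4-(benzyloxy)phenyl]ethenyl}-2,3-dihydro-1-benzofuran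
Product: 49 (2S,3S)-3-[(2S,3S)-3-(3,5-dihydroxyphenyl)-4-hydroxy-2-(4-hydroxyphenyl)-2,3-dihydro-1-benzofuran-6-yl]-2-(4-hydroxyphenyl)-6-[(E)-2-(4-hydroxyphenyl)ethenyl]-2,3-dihydro-1-benzofuran-4-ol
Conditions: BCl3 (1 M in CH2Cl2, 20 equiv), C6HMe5 (30 equiv), CH2Cl2, −78 → −40 °C; then MeOH
Reagents that add atoms: none
Why: Lewis-acid debenzylation with pentamethylbenzene as benzyl-cation scavenger removes all seven benzyl ethers without reducing the stilbene, and any reversible C2–O ionisation recloses to the trans dihydrofurans.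

**Compound list**

1 | methyl 4-bromo-3,5-dihydroxybenzoate | COC(=O)c1cc(O)c(Br)c(O)c1 | starting material
2 | methyl 4-bromo-3,5-bis(methoxymethoxy)benzoate | COCOc1cc(C(=O)OC)cc(OCOC)c1Br | intermediate
3 | methyl 3,5-bis(methoxymethoxy)-4-(prop-2-en-1-yl)benzoate | COCOc1cc(C(=O)OC)cc(OCOC)c1CC=C | intermediate
4 | methyl 4-(2,3-dihydroxypropyl)-3,5-bis(methoxymethoxy)benzoate (racemic, not isolated) | COCOc1cc(C(=O)OC)cc(OCOC)c1CC(O)CO | intermediate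
5 | methyl 3,5-bis(methoxymethoxy)-4-(2-oxoethyl)benzoate | COCOc1cc(C(=O)OC)cc(OCOC)c1CC=O | intermediate
6 | 2-[4-(methoxycarbonyl)-2,6-bis(methoxymethoxy)phenyl]acetic acid | COCOc1cc(C(=O)OC)cc(OCOC)c1CC(=O)O | intermediate
7 | (4S)-4-benzyl-1,3-oxazolidin-2-one | O=C1N[C@@H](Cc2ccccc2)CO1 | starting material
8 | 2-[4-(methoxycarbonyl)-2,6-bis(methoxymethoxy)phenyl]acetic pivalic anhydride (not isolated) | COCOc1cc(C(=O)OC)cc(OCOC)c1CC(=O)OC(=O)C(C)(C)C | intermediate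
9 | methyl 4-{2-[(4S)-4-benzyl-2-oxo-1,3-oxazolidin-3-yl]-2-oxoethyl}-3,5-bis(methoxymethoxy)benzoate | COCOc1cc(C(=O)OC)cc(OCOC)c1CC(=O)N1[C@@H](Cc2ccccc2)COC1=O | intermediate
10 | 4-(benzyloxy)benzaldehyde | O=Cc1ccc(OCc2ccccc2)cc1 | starting material
11 | methyl 4-{(Z)-2-[(4S)-4-benzyl-2-oxo-1,3-oxazolidin-3-yl]-2-[(dibutylboranyl)oxy]ethenyl}-3,5-bis(methoxymethoxy)benzoate (not isolated) | COCOc1cc(C(=O)OC)cc(OCOC)c1/C=C(\OB(CCCC)CCCC)N1[C@@H](Cc2ccccc2)COC1=O | intermediate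
12 | methyl 4-{(1S,2S)-1-[4-(benzyloxy)phenyl]-3-[(4S)-4-benzyl-2-oxo-1,3-oxazolidin-3-yl]-1-hydroxy-3-oxopropan-2-yl}-3,5-bis(methoxymethoxy)benzoate | COCOc1cc(C(=O)OC)cc(OCOC)c1[C@@H]([C@H](O)c1ccc(OCc2ccccc2)cc1)C(=O)N1[C@@H](Cc2ccccc2)COC1=O | intermediate
13 | methyl 4-{(1S,2R)-1-[4-(benzyloxy)phenyl]-1,3-dihydroxypropan-2-yl}-3,5-bis(methoxymethoxy)benzoate | COCOc1cc(C(=O)OC)cc(OCOC)c1[C@@H]([C@H](O)c1ccc(OCc2ccccc2)cc1)CO | intermediate
14 | methyl 4-{(1S,2R)-1-[4-(benzyloxy)phenyl]-1,3-dihydroxypropan-2-yl}-3,5-dihydroxybenzoate (not isolated) | COC(=O)c1cc(O)c([C@@H]([C@H](O)c2ccc(OCc3ccccc3)cc2)CO)c(O)c1 | intermediate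
15 | methyl (2S,3R)-2-[4-(benzyloxy)phenyl]-4-hydroxy-3-(hydroxymethyl)-2,3-dihydro-1-benzofuran-6-carboxylate | COC(=O)c1cc(O)c2c(c1)O[C@H](c1ccc(OCc3ccccc3)cc1)[C@H]2CO | intermediate
16 | methyl (2S,3R)-4-(benzyloxy)-2-[4-(benzyloxy)phenyl]-3-(hydroxymethyl)-2,3-dihydro-1-benzofuran-6-carboxylate | COC(=O)c1cc(OCc3ccccc3)c2c(c1)O[C@H](c1ccc(OCc3ccccc3)cc1)[C@H]2CO | intermediate
17 | methyl (2S,3S)-4-(benzyloxy)-2-[4-(benzyloxy)phenyl]-3-formyl-2,3-dihydro-1-benzofuran-6-carboxylate (not isolated) | COC(=O)c1cc(OCc3ccccc3)c2c(c1)O[C@H](c1ccc(OCc3ccccc3)cc1)[C@H]2C=O | intermediate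
18 | (2S,3S)-4-(benzyloxy)-2-[4-(benzyloxy)phenyl]-6-(methoxycarbonyl)-2,3-dihydro-1-benzofuran-3-carboxylic acid | COC(=O)c1cc(OCc3ccccc3)c2c(c1)O[C@H](c1ccc(OCc3ccccc3)cc1)[C@H]2C(=O)O | intermediate
19 | 6-methyl 3-(4,5,6,7-tetrachloro-1,3-dioxoisoindolin-2-yl) (2S,3S)-4-(benzyloxy)-2-[4-(benzyloxy)phenyl]-2,3-dihydro-1-benzofuran-3,6-dicarboxylate | COC(=O)c1cc(OCc3ccccc3)c2c(c1)O[C@H](c1ccc(OCc3ccccc3)cc1)[C@H]2C(=O)ON1C(=O)c2c(Cl)c(Cl)c(Cl)c(Cl)c2C1=O | intermediate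
20 | resorcinol (benzene-1,3-diol) | Oc1cccc(O)c1 | starting material
21 | 1,3-bis(methoxymethoxy)benzene | COCOc1cccc(OCOC)c1 | intermediate
22 | [2,6-bis(methoxymethoxy)phenyl]lithium (not isolated) | [Li]c1c(OCOC)cccc1OCOC | intermediate
23 | 2-[2,6-bis(methoxymethoxy)phenyl]ethan-1-ol | COCOc1cccc(OCOC)c1CCO | intermediate
24 | tert-butyl{2-[2,6-bis(methoxymethoxy)phenyl]ethoxy}dimethylsilane | COCOc1cccc(OCOC)c1CCO[Si](C)(C)C(C)(C)C | intermediate
25 | tert-butyl{2-[2,6-bis(methoxymethoxy)-4-(4,4,5,5-tetramethyl-1,3,2-dioxaborolan-2-yl)phenyl]ethoxy}dimethylsilane | COCOc1cc(B2OC(C)(C)C(C)(C)O2)cc(OCOC)c1CCO[Si](C)(C)C(C)(C)C | intermediate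
26 | [4-(2-{[tert-butyl(dimethyl)silyl]oxy}ethyl)-3,5-bis(methoxymethoxy)phenyl]boronic acid | COCOc1cc(B(O)O)cc(OCOC)c1CCO[Si](C)(C)C(C)(C)C | intermediate
27 | tert-butyl{2-[4-(DBF-A)-2,6-bis(methoxymethoxy)phenyl]ethoxy}dimethylsilane | COC(=O)c1cc(OCc3ccccc3)c2c(c1)O[C@H](c1ccc(OCc3ccccc3)cc1)[C@H]2c1cc(OCOC)c(CCO[Si](C)(C)C(C)(C)C)c(OCOC)c1 | intermediate
28 | 2-[4-(DBF-A)-2,6-bis(methoxymethoxy)phenyl]ethan-1-ol | COC(=O)c1cc(OCc3ccccc3)c2c(c1)O[C@H](c1ccc(OCc3ccccc3)cc1)[C@H]2c1cc(OCOC)c(CCO)c(OCOC)c1 | intermediate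
29 | 2-[4-(DBF-A)-2,6-bis(methoxymethoxy)phenyl]acetaldehyde (not isolated) | COC(=O)c1cc(OCc3ccccc3)c2c(c1)O[C@H](c1ccc(OCc3ccccc3)cc1)[C@H]2c1cc(OCOC)c(CC=O)c(OCOC)c1 | intermediate
30 | 2-[4-(DBF-A)-2,6-bis(methoxymethoxy)phenyl]acetic acid | COC(=O)c1cc(OCc3ccccc3)c2c(c1)O[C@H](c1ccc(OCc3ccccc3)cc1)[C@H]2c1cc(OCOC)c(CC(=O)O)c(OCOC)c1 | intermediate
31 | 2-[4-(DBF-A)-2,6-bis(methoxymethoxy)phenyl]acetic pivalic anhydride (not isolated) | COC(=O)c1cc(OCc3ccccc3)c2c(c1)O[C@H](c1ccc(OCc3ccccc3)cc1)[C@H]2c1cc(OCOC)c(CC(=O)OC(=O)C(C)(C)C)c(OCOC)c1 | intermediate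
32 | (4S)-4-benzyl-3-{2-[4-(DBF-A)-2,6-bis(methoxymethoxy)phenyl]acetyl}-1,3-oxazolidin-2-one | COC(=O)c1cc(OCc3ccccc3)c2c(c1)O[C@H](c1ccc(OCc3ccccc3)cc1)[C@H]2c1cc(OCOC)c(CC(=O)N2[C@@H](Cc3ccccc3)COC2=O)c(OCOC)c1 | intermediate
33 | (Z)-O-dibutylboron enolate of 32 (not isolated) | COC(=O)c1cc(OCc3ccccc3)c2c(c1)O[C@H](c1ccc(OCc3ccccc3)cc1)[C@H]2c1cc(OCOC)c(/C=C(\OB(CCCC)CCCC)N2[C@@H](Cc3ccccc3)COC2=O)c(OCOC)c1 | intermediate
34 | (4S)-4-benzyl-3-{(2S,3S)-3-[4-(benzyloxy)phenyl]-2-[4-(DBF-A)-2,6-bis(methoxymethoxy)phenyl]-3-hydroxypropanoyl}-1,3-oxazolidin-2-one | COC(=O)c1cc(OCc3ccccc3)c2c(c1)O[C@H](c1ccc(OCc3ccccc3)cc1)[C@H]2c1cc(OCOC)c([C@@H]([C@H](O)c2ccc(OCc3ccccc3)cc2)C(=O)N2[C@@H](Cc3ccccc3)COC2=O)c(OCOC)c1 | intermediate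
35 | (1S,2R)-1-[4-(benzyloxy)phenyl]-2-[4-(DBF-A)-2,6-bis(methoxymethoxy)phenyl]propane-1,3-diol | COC(=O)c1cc(OCc3ccccc3)c2c(c1)O[C@H](c1ccc(OCc3ccccc3)cc1)[C@H]2c1cc(OCOC)c([C@@H]([C@H](O)c2ccc(OCc3ccccc3)cc2)CO)c(OCOC)c1 | intermediate
36 | 2-{(1S,2R)-1-[4-(benzyloxy)phenyl]-1,3-dihydroxypropan-2-yl}-5-(DBF-A)benzene-1,3-diol (not isolated) | COC(=O)c1cc(OCc3ccccc3)c2c(c1)O[C@H](c1ccc(OCc3ccccc3)cc1)[C@H]2c1cc(O)c([C@@H]([C@H](O)c2ccc(OCc3ccccc3)cc2)CO)c(O)c1 | intermediate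
37 | (2S,3R)-2-[4-(benzyloxy)phenyl]-6-(DBF-A)-3-(hydroxymethyl)-2,3-dihydro-1-benzofuran-4-ol | COC(=O)c1cc(OCc3ccccc3)c2c(c1)O[C@H](c1ccc(OCc3ccccc3)cc1)[C@H]2c1cc(O)c2c(c1)O[C@H](c1ccc(OCc3ccccc3)cc1)[C@H]2CO | intermediate
38 | [(2S,3R)-4-(benzyloxy)-2-[4-(benzyloxy)phenyl]-6-(DBF-A)-2,3-dihydro-1-benzofuran-3-yl]methanol | COC(=O)c1cc(OCc3ccccc3)c2c(c1)O[C@H](c1ccc(OCc3ccccc3)cc1)[C@H]2c1cc(OCc3ccccc3)c2c(c1)O[C@H](c1ccc(OCc3ccccc3)cc1)[C@H]2CO | intermediate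
39 | (2S,3S)-4-(benzyloxy)-2-[4-(benzyloxy)phenyl]-6-(DBF-A)-2,3-dihydro-1-benzofuran-3-carbaldehyde (not isolated) | COC(=O)c1cc(OCc3ccccc3)c2c(c1)O[C@H](c1ccc(OCc3ccccc3)cc1)[C@H]2c1cc(OCc3ccccc3)c2c(c1)O[C@H](c1ccc(OCc3ccccc3)cc1)[C@H]2C=O | intermediate
40 | (2S,3S)-4-(benzyloxy)-2-[4-(benzyloxy)phenyl]-6-(DBF-A)-2,3-dihydro-1-benzofuran-3-carboxylic acid | COC(=O)c1cc(OCc3ccccc3)c2c(c1)O[C@H](c1ccc(OCc3ccccc3)cc1)[C@H]2c1cc(OCc3ccccc3)c2c(c1)O[C@H](c1ccc(OCc3ccccc3)cc1)[C@H]2C(=O)O | intermediate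
41 | 4,5,6,7-tetrachloro-1,3-dioxoisoindolin-2-yl (2S,3S)-4-(benzyloxy)-2-[4-(benzyloxy)phenyl]-6-(DBF-A)-2,3-dihydro-1-benzofuran-3-carboxylate | COC(=O)c1cc(OCc3ccccc3)c2c(c1)O[C@H](c1ccc(OCc3ccccc3)cc1)[C@H]2c1cc(OCc3ccccc3)c2c(c1)O[C@H](c1ccc(OCc3ccccc3)cc1)[C@H]2C(=O)ON1C(=O)c2c(Cl)c(Cl)c(Cl)c(Cl)c2C1=O | intermediate
42 | 3,5-bis(benzyloxy)phenylboronic acid | OB(O)c1cc(OCc2ccccc2)cc(OCc2ccccc2)c1 | starting material
43 | methyl (2S,3S)-4-(benzyloxy)-3-{(2S,3S)-4-(benzyloxy)-3-[3,5-bis(benzyloxy)phenyl]-2-[4-(benzyloxy)phenyl]-2,3-dihydro-1-benzofuran-6-yl}-2-[4-(benzyloxy)phenyl]-2,3-dihydro-1-benzofuran-6-carboxylate | COC(=O)c1cc(OCc3ccccc3)c2c(c1)O[C@H](c1ccc(OCc3ccccc3)cc1)[C@H]2c1cc(OCc3ccccc3)c2c(c1)O[C@H](c1ccc(OCc3ccccc3)cc1)[C@H]2c1cc(OCc2ccccc2)cc(OCc2ccccc2)c1 | intermediate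
44 | [(2S,3S)-4-(benzyloxy)-3-{(2S,3S)-4-(benzyloxy)-3-[3,5-bis(benzyloxy)phenyl]-2-[4-(benzyloxy)phenyl]-2,3-dihydro-1-benzofuran-6-yl}-2-[4-(benzyloxy)phenyl]-2,3-dihydro-1-benzofuran-6-yl]methanol | OCc1cc(OCc3ccccc3)c2c(c1)O[C@H](c1ccc(OCc3ccccc3)cc1)[C@H]2c1cc(OCc3ccccc3)c2c(c1)O[C@H](c1ccc(OCc3ccccc3)cc1)[C@H]2c1cc(OCc2ccccc2)cc(OCc2ccccc2)c1 | intermediate
45 | (2S,3S)-4-(benzyloxy)-3-{(2S,3S)-4-(benzyloxy)-3-[3,5-bis(benzyloxy)phenyl]-2-[4-(benzyloxy)phenyl]-2,3-dihydro-1-benzofuran-6-yl}-2-[4-(benzyloxy)phenyl]-2,3-dihydro-1-benzofuran-6-carbaldehyde | O=Cc1cc(OCc3ccccc3)c2c(c1)O[C@H](c1ccc(OCc3ccccc3)cc1)[C@H]2c1cc(OCc3ccccc3)c2c(c1)O[C@H](c1ccc(OCc3ccccc3)cc1)[C@H]2c1cc(OCc2ccccc2)cc(OCc2ccccc2)c1 | intermediate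
46 | 4-(benzyloxy)benzyl chloride | ClCc1ccc(OCc2ccccc2)cc1 | starting material
47 | diethyl [4-(benzyloxy)benzyl]phosphonate | CCOP(=O)(OCC)Cc1ccc(OCc2ccccc2)cc1 | intermediate
48 | (2S,3S)-4-(benzyloxy)-3-{(2S,3S)-4-(benzyloxy)-3-[3,5-bis(benzyloxy)phenyl]-2-[4-(benzyloxy)phenyl]-2,3-dihydro-1-benzofuran-6-yl}-2-[4-(benzyloxy)phenyl]-6-{(E)-2-[4-(benzyloxy)phenyl]ethenyl}-2,3-dihydro-1-benzofuran | C(c1ccccc1)Oc1ccc(/C=C/c2cc(OCc3ccccc3)c3c(c2)O[C@H](c2ccc(OCc4ccccc4)cc2)[C@H]3c2cc(OCc3ccccc3)c3c(c2)O[C@H](c2ccc(OCc4ccccc4)cc2)[C@H]3c2cc(OCc3ccccc3)cc(OCc3ccccc3)c2)cc1 | intermediate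
49 | (2S,3S)-3-[(2S,3S)-3-(3,5-dihydroxyphenyl)-4-hydroxy-2-(4-hydroxyphenyl)-2,3-dihydro-1-benzofuran-6-yl]-2-(4-hydroxyphenyl)-6-[(E)-2-(4-hydroxyphenyl)ethenyl]-2,3-dihydro-1-benzofuran-4-ol | Oc1ccc(/C=C/c2cc(O)c3c(c2)O[C@H](c2ccc(O)cc2)[C@H]3c2cc(O)c3c(c2)O[C@H](c2ccc(O)cc2)[C@H]3c2cc(O)cc(O)c2)cc1 | target

**Step count and weak points**

Total: 32 steps. Longest linear sequence: 26 steps (steps 1–11, 17–29, 31, 32). Steps 12–16 (ring-B boronic acid) and step 30 (phosphonate) are side branches.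

The three steps most likely to fail:

Step 17 (its twin, step 27, shares the risk). The decarboxylative arylation at the hindered benzylic C3 could give radical dimer, the benzofuran from loss of hydrogen, or a poor trans:cis ratio. The fallback sets out from boronic acid 26 and acid 18 and comes back at 27, replacing the boron nucleophile by an organozinc under room-temperature Negishi-type conditions. Boronic acid 26 is iodo-deboronated (I2, K2CO3, MeCN, 80 °C) to tert-butyl{2-[4-iodo-2,6-bis(methoxymethoxy)phenyl]ethoxy}dimethylsilane F7. Iodine–magnesium exchange (i-PrMgCl·LiCl, THF, −20 °C) gives [4-(2-{[tert-butyl(dimethyl)silyl]oxy}ethyl)-3,5-bis(methoxymethoxy)phenyl]magnesium chloride F8, and transmetalation with ZnCl2 gives [4-(2-{[tert-butyl(dimethyl)silyl]oxy}ethyl)-3,5-bis(methoxymethoxy)phenyl]zinc chloride F9. Acid 18 is esterified (N-hydroxyphthalimide, i-PrN=C=N-i-Pr, DMAP) to 6-methyl 3-(1,3-dioxoisoindolin-2-yl) (2S,3S)-4-(benzyloxy)-2-[4-(benzyloxy)phenyl]-2,3-dihydro-1-benzofuran-3,6-dicarboxylate F10. F10 is then coupled with F9 (NiCl2·glyme 20 mol %, 4,4'-di-tert-butyl-2,2'-bipyridine 40 mol %, THF/DMF, rt) to give 27.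

Step 8 (twin: step 23). The benzylic cation next to a free CH2OH can lose formaldehyde (retro-Prins) to a stilbene, eliminate, or give a poor trans:cis ratio. The fallback sets out from diol 13 and comes back at 16, blocking the primary alcohol before ionisation and unmasking it only after the ring is closed. Selective acylation of 13 (t-BuCOCl, pyridine, CH2Cl2, 0 °C) gives methyl 4-{(1S,2R)-1-[4-(benzyloxy)phenyl]-1-hydroxy-3-(pivaloyloxy)propan-2-yl}-3,5-bis(methoxymethoxy)benzoate F4. MOM removal and cyclisation (HCl in MeOH, rt; can now be pushed harder) give methyl (2S,3R)-2-[4-(benzyloxy)phenyl]-4-hydroxy-3-[(pivaloyloxy)methyl]-2,3-dihydro-1-benzofuran-6-carboxylate F5. Benzylation (BnBr, K2CO3, acetone) gives methyl (2S,3R)-4-(benzyloxy)-2-[4-(benzyloxy)phenyl]-3-[(pivaloyloxy)methyl]-2,3-dihydro-1-benzofuran-6-carboxylate F6, and methanolysis of the pivalate (NaOMe, MeOH, 40 °C; the methyl ester only exchanges with itself) returns 16.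

Step 6 (twin: step 21). The doubly ortho-substituted arylacetyl enolate may add sluggishly or with eroded selectivity. The fallback sets out from acid 6 and comes back at diol 13, replacing the aldol by a Claisen-type C-acylation of the imide enolate followed by chelation-controlled reduction. Because acylation of the chelated enolate occurs on the face opposite to that of the boron aldol, the enantiomeric auxiliary is used. Acid 6 is coupled (t-BuCOCl, Et3N, then LiCl) with (4R)-4-benzyl-1,3-oxazolidin-2-one to give methyl 4-{2-[(4R)-4-benzyl-2-oxo-1,3-oxazolidin-3-yl]-2-oxoethyl}-3,5-bis(methoxymethoxy)benzoate F1. Its sodium enolate (NaN(SiMe3)2, THF, −78 °C) is acylated with 4-(benzyloxy)benzoyl chloride to give methyl 4-{(2S)-1-[4-(benzyloxy)phenyl]-3-[(4R)-4-benzyl-2-oxo-1,3-oxazolidin-3-yl]-1,3-dioxopropan-2-yl}-3,5-bis(methoxymethoxy)benzoate F2. Reduction with Zn(BH4)2 (CH2Cl2/Et2O, −20 °C) gives the syn alcohol methyl 4-{(1S,2S)-1-[4-(benzyloxy)phenyl]-3-[(4R)-4-benzyl-2-oxo-1,3-oxazolidin-3-yl]-1-hydroxy-3-oxopropan-2-yl}-3,5-bis(methoxymethoxy)benzoate F3, and LiBH4 (as in step 7) gives 13.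

**Further compounds**

F1 | step 6 | methyl 4-{2-[(4R)-4-benzyl-2-oxo-1,3-oxazolidin-3-yl]-2-oxoethyl}-3,5-bis(methoxymethoxy)benzoate | COCOc1cc(C(=O)OC)cc(OCOC)c1CC(=O)N1[C@H](Cc2ccccc2)COC1=O
F2 | step 6 | methyl 4-{(2S)-1-[4-(benzyloxy)phenyl]-3-[(4R)-4-benzyl-2-oxo-1,3-oxazolidin-3-yl]-1,3-dioxopropan-2-yl}-3,5-bis(methoxymethoxy)benzoate | COCOc1cc(C(=O)OC)cc(OCOC)c1[C@@H](C(=O)c1ccc(OCc2ccccc2)cc1)C(=O)N1[C@H](Cc2ccccc2)COC1=O
F3 | step 6 | methyl 4-{(1S,2S)-1-[4-(benzyloxy)phenyl]-3-[(4R)-4-benzyl-2-oxo-1,3-oxazolidin-3-yl]-1-hydroxy-3-oxopropan-2-yl}-3,5-bis(methoxymethoxy)benzoate | COCOc1cc(C(=O)OC)cc(OCOC)c1[C@@H]([C@H](O)c1ccc(OCc2ccccc2)cc1)C(=O)N1[C@H](Cc2ccccc2)COC1=O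
F4 | step 8 | methyl 4-{(1S,2R)-1-[4-(benzyloxy)phenyl]-1-hydroxy-3-(pivaloyloxy)propan-2-yl}-3,5-bis(methoxymethoxy)benzoate | COCOc1cc(C(=O)OC)cc(OCOC)c1[C@@H]([C@H](O)c1ccc(OCc2ccccc2)cc1)COC(=O)C(C)(C)C
F5 | step 8 | methyl (2S,3R)-2-[4-(benzyloxy)phenyl]-4-hydroxy-3-[(pivaloyloxy)methyl]-2,3-dihydro-1-benzofuran-6-carboxylate | COC(=O)c1cc(O)c2c(c1)O[C@H](c1ccc(OCc3ccccc3)cc1)[C@H]2COC(=O)C(C)(C)C
F6 | step 8 | methyl (2S,3R)-4-(benzyloxy)-2-[4-(benzyloxy)phenyl]-3-[(pivaloyloxy)methyl]-2,3-dihydro-1-benzofuran-6-carboxylate | COC(=O)c1cc(OCc3ccccc3)c2c(c1)O[C@H](c1ccc(OCc3ccccc3)cc1)[C@H]2COC(=O)C(C)(C)C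
F7 | step 17 | tert-butyl{2-[4-iodo-2,6-bis(methoxymethoxy)phenyl]ethoxy}dimethylsilane | COCOc1cc(I)cc(OCOC)c1CCO[Si](C)(C)C(C)(C)C
F8 | step 17 | [4-(2-{[tert-butyl(dimethyl)silyl]oxy}ethyl)-3,5-bis(methoxymethoxy)phenyl]magnesium chloride | COCOc1cc([Mg]Cl)cc(OCOC)c1CCO[Si](C)(C)C(C)(C)C
F9 | step 17 | [4-(2-{[tert-butyl(dimethyl)silyl]oxy}ethyl)-3,5-bis(methoxymethoxy)phenyl]zinc chloride | COCOc1cc([Zn]Cl)cc(OCOC)c1CCO[Si](C)(C)C(C)(C)C
F10 | step 17 | 6-methyl 3-(1,3-dioxoisoindolin-2-yl) (2S,3S)-4-(benzyloxy)-2-[4-(benzyloxy)phenyl]-2,3-dihydro-1-benzofuran-3,6-dicarboxylate | COC(=O)c1cc(OCc3ccccc3)c2c(c1)O[C@H](c1ccc(OCc3ccccc3)cc1)[C@H]2C(=O)ON1C(=O)c2ccccc2C1=O
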